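**Assumption:** the target, nonadecyl 3-(4-hydroxyphenyl)propanoate, has no stereocentre and no stereogenic double bond, so no enantiocontrol is needed. The one stereocentre that appears on the way (in the aldol adduct) is made racemic and is destroyed in the next step.

**Retrosynthetic overview**
1. The target is acyclic apart from the benzene ring, which is bought in the aldehyde; no ring is formed in the route.
2. Target ⇒ one-pot C=C hydrogenation and O-benzyl hydrogenolysis of nonadecyl (E)-4-(benzyloxy)cinnamate.
3. Cinnamate ⇒ dehydration of the β-hydroxy ester (aldol adduct).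
4. β-Hydroxy ester ⇒ key Cα–Cβ bond by intermolecular directed aldol addition of the lithium enolate of nonadecyl acetate to 4-(benzyloxy)benzaldehyde.
5. Nonadecyl acetate ⇒ nonadecan-1-ol + acetic anhydride.

**Route**

Step 1
Reactants: 1 nonadecan-1-ol; 2 acetic anhydride
Product: 3 nonadecyl acetate
Conditions: Ac2O (1.5 equiv), DMAP (5 mol %), pyridine, rt, 3 h
Reagents that add atoms: none
Why: DMAP-catalysed O-acylation (esterification) of an unhindered primary alcohol with an anhydride is essentially quantitative and creates no stereocentre.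

Step 2
Reactants: 3 nonadecyl acetate; 4 4-(benzyloxy)benzaldehyde
Product: 7 nonadecyl 3-[4-(benzyloxy)phenyl]-3-hydroxypropanoate (racemic), via lithium ester enolate 5 (not isolated), via lithium aldolate 6 (not isolated)
Conditions: LDA (commercial solution, 1.2 equiv), THF, −78 °C, 3 (1.15 equiv) added dropwise in THF, 45 min; then 4 (1.0 equiv) in THF, −78 °C, 1 h; AcOH in THF at −78 °C, then aqueous work-up
Reagents that add atoms: none
Why: This is a directed (crossed) aldol addition in which the preformed lithium ester enolate adds cleanly at −78 °C to the non-enolisable aromatic aldehyde; the carbinol stereocentre forms racemic, which does not matter because step 3 removes it.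

Step 3
Reactants: 7 nonadecyl 3-[4-(benzyloxy)phenyl]-3-hydroxypropanoate (racemic)
Product: 9 nonadecyl (E)-3-[4-(benzyloxy)phenyl]prop-2-enoate, via benzylic mesylate 8 (not isolated)
Conditions: MsCl (1.5 equiv), Et3N (3 equiv), CH2Cl2, 0 °C, 1 h; then DBU (2 equiv), 0 °C to rt
Reagents that add atoms: none
Why: Mesylation followed by E1cB elimination (aldol dehydration) removes the acidic α-hydrogen and the benzylic leaving group to give the conjugated cinnamate, and the E isomer results as the thermodynamically favoured product.

Step 4
Reactants: 9 nonadecyl (E)-3-[4-(benzyloxy)phenyl]prop-2-enoate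
Product: 10 nonadecyl 3-(4-hydroxyphenyl)propanoate
Conditions: H2 (1 atm), 10% Pd/C, EtOAc/EtOH 1:1, rt
Reagents that add atoms: none
Why: Heterogeneous catalytic hydrogenation saturates the conjugated alkene and hydrogenolyses the aryl benzyl ether in the same flask, while the alkyl ester and the arene are inert under these conditions; no stereocentre is present in the product.

**Compound list**
1 | nonadecan-1-ol | CCCCCCCCCCCCCCCCCCCO | starting material
2 | acetic anhydride | CC(=O)OC(C)=O | starting material
3 | nonadecyl acetate | CCCCCCCCCCCCCCCCCCCOC(C)=O | intermediate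
4 | 4-(benzyloxy)benzaldehyde | O=Cc1ccc(OCc2ccccc2)cc1 | starting material
5 | lithium 1-(nonadecyloxy)ethen-1-olate (lithium enolate of 3, not isolated) | CCCCCCCCCCCCCCCCCCCOC(=C)[O-].[Li+] | intermediate
6 | lithium 1-[4-(benzyloxy)phenyl]-3-(nonadecyloxy)-3-oxopropan-1-olate (racemic lithium aldolate, not isolated) | CCCCCCCCCCCCCCCCCCCOC(=O)CC([O-])c1ccc(OCc2ccccc2)cc1.[Li+] | intermediate
7 | nonadecyl 3-[4-(benzyloxy)phenyl]-3-hydroxypropanoate (racemic) | CCCCCCCCCCCCCCCCCCCOC(=O)CC(O)c1ccc(OCc2ccccc2)cc1 | intermediate
8 | nonadecyl 3-[4-(benzyloxy)phenyl]-3-[(methylsulfonyl)oxy]propanoate (racemic, not isolated) | CCCCCCCCCCCCCCCCCCCOC(=O)CC(OS(C)(=O)=O)c1ccc(OCc2ccccc2)cc1 | intermediate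
9 | nonadecyl (E)-3-[4-(benzyloxy)phenyl]prop-2-enoate | CCCCCCCCCCCCCCCCCCCOC(=O)/C=C/c1ccc(OCc2ccccc2)cc1 | intermediate
10 | nonadecyl 3-(4-hydroxyphenyl)propanoate | CCCCCCCCCCCCCCCCCCCOC(=O)CCc1ccc(O)cc1 | target

**Summary**
Total step count: 4. Longest linear sequence: 4 steps (1 → 3 → 7 → 9 → 10).

Three steps most likely to fail, each with a fallback:

Step 2 (aldol). The waxy C19 acetate or its enolate may be poorly soluble in THF at −78 °C, and any warming invites self-Claisen condensation, so conversion may be low. The fallback sets out from 4, with 1 as the alcohol partner, and comes back to the route at 9, bypassing 7 and step 3. Aldehyde 4 is condensed with malonic acid in pyridine with catalytic piperidine at 90–100 °C (Knoevenagel–Doebner, an aldol-type condensation run warm). The 2-{[4-(benzyloxy)phenyl]methylidene}propanedioic acid F1 formed in the flask decarboxylates to (E)-3-[4-(benzyloxy)phenyl]prop-2-enoic acid F2. F2 is then esterified with alcohol 1 (EDC·HCl, DMAP, CH2Cl2, rt, Steglich esterification) to give 9.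

Step 3 (dehydration). The p-alkoxy-activated benzylic mesylate 8 ionises easily and may give benzylic chloride or retro-aldol products with base. The fallback sets out from 7 and comes back at 10. Instead of eliminating, the electron-rich benzylic hydroxyl is removed reductively by ionic hydrogenation (Et3SiH, TFA, CH2Cl2, 0 °C, short reaction time to spare the benzyl ether), giving nonadecyl 3-[4-(benzyloxy)phenyl]propanoate F3. The benzyl ether of F3 is then hydrogenolysed (H2, Pd/C, EtOAc/EtOH, rt) to give 10.

Step 4 (hydrogenation/hydrogenolysis). Sulfur or amine residues from step 3 can poison Pd/C, and the waxy ester may be poorly soluble, so the O-debenzylation may stall. The fallback sets out from 9 and comes back at 10 without any metal catalyst. The benzyl ether is first cleaved with BCl3 and pentamethylbenzene as cation scavenger (CH2Cl2, −78 °C), which leaves the ester and alkene intact and gives nonadecyl (E)-3-(4-hydroxyphenyl)prop-2-enoate F4. The alkene of F4 is then reduced with diimide generated in situ (2-nitrobenzenesulfonyl hydrazide, Et3N, THF, rt) to give 10.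

**Further compounds**
F1 | step 2 | 2-{[4-(benzyloxy)phenyl]methylidene}propanedioic acid | OC(=O)C(=Cc1ccc(OCc2ccccc2)cc1)C(O)=O
F2 | step 2 | (E)-3-[4-(benzyloxy)phenyl]prop-2-enoic acid | OC(=O)/C=C/c1ccc(OCc2ccccc2)cc1
F3 | step 3 | nonadecyl 3-[4-(benzyloxy)phenyl]propanoate | CCCCCCCCCCCCCCCCCCCOC(=O)CCc1ccc(OCc2ccccc2)cc1
F4 | step 4 | nonadecyl (E)-3-(4-hydroxyphenyl)prop-2-enoate | CCCCCCCCCCCCCCCCCCCOC(=O)/C=C/c1ccc(O)cc1
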